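## Structural features

The target is a resveratrol-type trimer made of two 2,3-trans-2,3-dihydrobenzofurans. Unit 1 carries a 4-hydroxyphenyl group at C2, a hydroxyl at C6, a (Z)-4-hydroxystyryl arm at C4, and at C3 the benzo ring of unit 2, bonded through C5 of unit 2. Unit 2 carries a 4-hydroxyphenyl group at C2, a 3,5-dihydroxyphenyl group at C3 and a hydroxyl at C7. Re-derived from the structure, the four stereocentres are (2S,3S) in unit 1 and (2R,3R) in unit 2. They form two adjacent pairs held apart by an aromatic ring, so neither pair can steer the other and each needs its own source of absolute configuration. The fragile elements are the cis-stilbene (acid, light and metal surfaces isomerise it), the two benzylic aryl ether bonds O1–C2 (a 4-oxygenated aryl group lets them ionise to a quinone methide type cation) and seven air-sensitive phenols. The real difficulty is absolute control of two independent trans pairs together with a deprotection that spares the O1–C2 bonds and the Z alkene. The key step exploits unit 2: C2 bears O1, H and a 4-oxygenated phenyl group, which is the pattern of an O-arylated mandelic acid and is accessible in enantiopure form. C3a is the only open ortho carbon of the 2-methoxyphenyl ether ring, because C7 holds the methoxy group, so a C3–C3a closure has one possible regiochemistry. Unit 1 shows the same pattern at C2/C3/C3a and is closed the same way.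

## Logic of the disconnections

29 to 28. The Z C=C bond is traced back to the C≡C bond of 28. The cis-stilbene is the most isomerisation-prone part of the molecule, so it is made last and nothing acidic follows it. Every earlier step then handles a robust, linear alkyne. The forward step must stop at the alkene on a free heptaphenol.

28 to 27 to 26. The seven O–H bonds are traced to three O–S bonds (27) and behind them four O–CH3 bonds (26). The methyl ethers are removed while the sulfonates are still in place, because the electron-poor sulfonyloxyphenyl groups keep both O1–C2 bonds and the triple bond from reacting with the Lewis acid. The forward steps need a demethylation that leaves sulfonates alone and then a basic sulfonate cleavage under exclusion of air.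

26 to 23 + 25. The bond between the alkyne carbon and the 4-oxygenated phenyl ring is cut. This removes a whole aryl unit in a single coupling, and 25 is one step from 24. The coupling must occur at the iodide only and leave three aryl sulfonates untouched.

23 to 21 to 20. The alkyne carbon bonded to C4 of unit 1 is the ester carbon of 20, and the terminal carbon is added by a one-carbon homologation of the aldehyde. The ester is kept this long because it decides the regiochemistry of the ring closure that gives 20. The cost is two extra steps and a base-mediated homologation next to an acidic C3–H.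

20 to 19. The C3–C3a bond of unit 1 is cut, leaving an aryl ether with a benzylic alcohol at C3. This is the disconnection of the key step applied a second time: C2 is already in place and C3 follows from it. The forward step needs attack by the ring carbon para to methoxy and ortho to the ester, and trans closure.

19 to 18 to 12 + 15. The bond between C3 of unit 1 and C5 of unit 2 is cut, through the ketone 18, into an aryl nucleophile derived from 12 and the amide 15. This is the convergent point: each half carries one stereocentre pair or its source. The aryl metal must be generated from 12 without touching its sulfonate, and must add to the amide but not to the benzoate.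

15 to 13 + 14. The O1–C2 ether bond of unit 1 is cut next to the carbonyl group, where substitution with inversion is reliable. The forward step must give clean inversion without ionisation.

12 to 11 (key step). The C3–C3a bond of unit 2 is cut, leaving the 2-aryloxy-1,2-diarylethanol 11. Ring, bond and C3 stereocentre are all bought from a single stereocentre at C2. Two design changes are built into 11. A bromine sits para to the ether oxygen: it becomes the handle at C5 for the union and blocks the most nucleophilic open ring carbon against intermolecular attack, at the cost of a somewhat less nucleophilic arene. The phenol protecting group is a toluenesulfonate instead of a methanesulfonate: it is just as electron-poor but has no acidic S–CH3 protons, so it survives the aryl-metal reagents used to make 11 and 19.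

11 to 7 + 8. The bond from the carbinol carbon to the dimethoxyphenyl ring is cut, via the aldehyde 9 and the Grignard reagent 10. The carbinol configuration is irrelevant because it is erased in the key step. The α-aryloxy aldehyde must not be handled, since it would epimerise at the future C2.

7 to 4 + 6. The aryl ether bond at the future C2 of unit 2 is cut, as for 15 but in the opposite enantiomeric series.

4 and 13 to 5 and 3, then 2 and 1. Both C2 stereocentres are traced to the two enantiomers of one racemic α-hydroxy ester, separated by an enzymatic acylation; 4 feeds unit 2 and 5 (through 13) feeds unit 1, so neither half is wasted. Deamination of an arylglycine was set aside as the source of 4: with a 4-oxygenated aryl group the diazonium ion can ionise to a quinone methide type cation, so retention cannot be relied on, and nitrous acid also attacks the phenol ring. The phenol is sulfonylated before the stereocentre is resolved, for the same reason.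

25 to 24. The O–S bond is cut; the sulfonate keeps the coupled alkyne electron-poor during demethylation.

## Other disconnections considered

Alternative 1: The cut is again C3–C3a of unit 1, but the bond is made by migration. (2S)-Naringenin A1 would be converted to its 7,4'-dimethyl ether 5-triflate A2. With PhI(OAc)2 in HC(OMe)3/H2SO4 the enol ether of A2 is attacked at C3, the fused aryl carbon shifts from the carbonyl carbon to C3, and the pyranone contracts to the trans ester A3.
- In its favour: ring A arrives with the right oxygen pattern, the triflate at C4 is a ready handle for the alkyne, and C2 comes from a natural product in the (2S) series that unit 1 needs. On ring A regiochemistry this is better than the chosen plan, which relies on an ester to bias the ring closure. It is also shorter for unit 1 alone.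
- Against it here: C3 of A3 carries a carboxyl carbon where the target has a bond to an aromatic carbon of unit 2. After saponification, a decarboxylative C(sp3)–C(sp2) coupling with a bromide such as 12 would be needed at a centre β to an aryloxy leaving group. The flavanone stereocentre can racemise through the open chalcone under the acidic conditions. The 4-methoxyphenyl group at C2 leaves the O1–C2 bond open to ionisation in the final demethylation.
- Comparison: mechanistically the migration is concerted and trans-selective, equal to the chosen closure. It does nothing for unit 2, so a route based on it would still need a step like step 6. Overall the step count would not fall, and the union would be the weak point.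

Alternative 2: The cut is O1–C2 of unit 1. Anodic oxidation of phenol A4 in (CF3)2CHOH with 2,6-lutidine would give the para-quinone methide A5. The neighbouring ring phenol adds to it and closes the furan ring to the trans product A6.
- In its favour: the closure is mild, reagent-free and under thermodynamic control, with no cation next to a migrating group. Mechanistically it is safer than the Friedel–Crafts closure of step 11. It leaves the C2 aryl group as a free phenol, one protecting group fewer than in 20. The C4 ester is the same handle as in 20, so the two plans are equal there.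
- Against it here: A4 needs the C3 stereocentre set absolutely in an open-chain 1,1,2-triarylethane, for which there is no simple source, whereas the chosen plan obtains C3 from C2. The anode must oxidise the 4-hydroxybenzyl arm without touching the other electron-rich rings or the product phenol. Unit 2 in A6 carries a 4-methoxyphenyl group at C2, so the last demethylation is less safe than with the sulfonates of 26.
- Comparison: relative configuration is equally secure, absolute configuration less so, and the step count would be similar or higher once A4 is made.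

Alternative 3: The cut is C2–C3 of unit 1. Hydrazone A7 would be oxidised with MnO2 to the diaryldiazomethane A8, and its carbene on Rh2(PTAD)4 (dirhodium tetrakis[N-phthaloyl-1-adamantylglycinate], divalent rhodium) of the enantiomeric series that gives 3S in unit 1 would insert into the benzylic C–H bond of the ether to give the 2,3-cis product A9.
- In its favour: the catalyst sets C3 absolutely, whatever unit 2 looks like. Ring A regiochemistry is fixed by the aldehyde used to build A7. The bromine at C4 can be coupled to the alkyne directly, which is better than the chosen plan by the two steps that turn the ester of 20 into an alkyne.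
- Against it here: the insertion gives the cis ring, so C2 must then be epimerised through ionisation of O1–C2. That requires an electron-rich C2 aryl group, the very feature that makes the ring fragile to BBr3 later and that the chosen plan removes. The hydrazone has to form at a ketone flanked by two ortho substituents. Catalyst and substrate chirality may be mismatched.
- Comparison: on structure it is the equal of the chosen plan for unit 1. On mechanism it replaces a cation by a metal carbene, which has no rearrangement risk but needs an epimerisation. In step count the two are about equal (union, oxidation, hydrazone, insertion, epimerisation against union, reduction, closure and two steps for the alkyne carbon).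

Key step: step 6

Remark (check of the structures): the descriptors were re-derived and need no correction. The ether-bearing carbon of 11 is S and becomes C2 (R) of 12 without any change of geometry, only of priorities.
Remark (assumption): the lipase is taken to acylate the (S)-alcohol of 3, the usual preference for mandelic esters. The carbinol centres of 11 and 19 are left as mixtures because both epimers give the same cation.
Shorthand: Ts = 4-methylbenzenesulfonyl (tosyl); U2 = (2R,3R)-3-(3,5-dimethoxyphenyl)-7-methoxy-2-[4-(tosyloxy)phenyl]-2,3-dihydro-1-benzofuran-5-yl.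

## Steps

Step 1
Reactants: 1 (RS)-4-hydroxymandelic acid
Product: 2 methyl (RS)-2-hydroxy-2-(4-hydroxyphenyl)acetate
Conditions: MeI, KHCO3, DMF, rt
Reagents that add atoms: iodomethane, CI
Why: Carboxylate O-alkylation (SN2); hydrogencarbonate deprotonates only the acid, so neither hydroxyl is methylated and an acid-catalysed esterification, which would solvolyse the 4-hydroxybenzylic alcohol, is avoided.

Step 2
Reactants: 2 methyl (RS)-2-hydroxy-2-(4-hydroxyphenyl)acetate
Product: 3 methyl (RS)-2-hydroxy-2-[4-(tosyloxy)phenyl]acetate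
Conditions: TsCl, K2CO3, acetone, rt
Reagents that add atoms: 4-methylbenzenesulfonyl chloride, Cc1ccc(cc1)S(Cl)(=O)=O
Why: Phenoxide sulfonylation; carbonate does not deprotonate the secondary alcohol, so only the phenol reacts, and the aryl group is made electron-poor before any stereocentre exists.

Step 3
Reactants: 3 methyl (RS)-2-hydroxy-2-[4-(tosyloxy)phenyl]acetate
Product: 4 methyl (R)-2-hydroxy-2-[4-(tosyloxy)phenyl]acetate (unreacted alcohol) together with 5 methyl (S)-2-acetoxy-2-[4-(tosyloxy)phenyl]acetate (acylated enantiomer)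
Conditions: Burkholderia cepacia lipase (immobilised), vinyl acetate, t-BuOMe, 35 °C, stopped near half conversion
Reagents that add atoms: vinyl acetate, CC(=O)OC=C
Why: Lipase-catalysed kinetic resolution by irreversible transesterification; the enzyme should acylate the (S)-alcohol, leaving 4 as the (R)-alcohol and giving 5 as the (S)-acetate, which fixes C2 of unit 2 and of unit 1 respectively. Either fraction can be brought to optical purity by crystallisation or a second pass.

Step 4
Reactants: 4 methyl (R)-2-hydroxy-2-[4-(tosyloxy)phenyl]acetate; 6 4-bromo-2-methoxyphenol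
Product: 7 methyl (S)-2-(4-bromo-2-methoxyphenoxy)-2-[4-(tosyloxy)phenyl]acetate
Conditions: PPh3, DIAD, toluene, 0 °C to rt
Reagents that add atoms: none
Why: Mitsunobu etherification, SN2 with inversion at the carbonyl-activated benzylic carbon, (R) to (S); the sulfonyloxyphenyl group disfavours an ionisation that would erode the configuration.

Step 5
Reactants: 7 methyl (S)-2-(4-bromo-2-methoxyphenoxy)-2-[4-(tosyloxy)phenyl]acetate; 8 1-bromo-3,5-dimethoxybenzene
Product: 11 (1RS,2S)-2-(4-bromo-2-methoxyphenoxy)-1-(3,5-dimethoxyphenyl)-2-[4-(tosyloxy)phenyl]ethan-1-ol, via aldehyde 9 (not isolated), via aryl Grignard reagent 10 (not isolated)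
Conditions: 8, Mg, THF, rt; 7, i-Bu2AlH, CH2Cl2, −78 °C; then 10 (3 equiv), −78 to 0 °C; aq. potassium sodium tartrate
Reagents that add atoms: none
Why: Tandem ester reduction and Grignard addition; the aluminium hemiacetal releases aldehyde 9 only in the presence of the nucleophile, so the enolisable α-aryloxy aldehyde is never handled and C2 should keep its configuration. The new carbinol centre is uncontrolled and is erased in step 6.

Step 6
Reactants: 11 (1RS,2S)-2-(4-bromo-2-methoxyphenoxy)-1-(3,5-dimethoxyphenyl)-2-[4-(tosyloxy)phenyl]ethan-1-ol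
Product: 12 (2R,3R)-5-bromo-3-(3,5-dimethoxyphenyl)-7-methoxy-2-[4-(tosyloxy)phenyl]-2,3-dihydro-1-benzofuran
Conditions: TfOH (20 mol %), (CF3)2CHOH–CH2Cl2, 0.01 M, 0 °C to rt
Reagents that add atoms: none
Why: Protonation of either carbinol epimer and loss of water in the strongly ionising, non-nucleophilic fluoroalcohol should give the secondary benzylic cation at C3, so both epimers converge. The free ortho carbon of the 4-bromo-2-methoxyphenyl ether attacks this cation in an intramolecular electrophilic aromatic substitution and loss of the ring proton restores aromaticity; the closest known reaction type is the acid-promoted Friedel–Crafts cycloalkylation of 2-aryloxy benzylic alcohols to 3-aryl-2,3-dihydrobenzofurans. The five-membered ring closes through C3–C3a with the attacked arene bond C3a–C7a inside the new ring, a 5-endo closure with respect to the arene, feasible because the free cationic carbon can rotate into overlap. The one new stereocentre, C3, is controlled by C2: in the envelope-like transition state the dimethoxyphenyl group on the planar cation turns away from the aryl group on C2, giving the 2,3-trans (2R,3R) ring. Regioselectivity is fixed by the substrate, since one ortho position carries the methoxy group, the para position carries bromine and the tether reaches no other carbon. Chemoselectivity rests on the tosyloxyphenyl group, which is too electron-poor to bridge as a phenonium ion, to stabilise a cation at C2 after an aryloxy or hydride shift, or to let C2–O ionise, so C2 keeps its configuration. High dilution keeps the dimethoxyphenyl ring of a second molecule from capturing the cation.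

Step 7
Reactants: 5 methyl (S)-2-acetoxy-2-[4-(tosyloxy)phenyl]acetate
Product: 13 (S)-2-hydroxy-N-methoxy-N-methyl-2-[4-(tosyloxy)phenyl]acetamide
Conditions: MeNH(OMe)·HCl, i-PrMgCl, THF, −20 to 0 °C
Reagents that add atoms: N,O-dimethylhydroxylamine hydrochloride, CNOC.Cl
Why: Aminolysis by the chloromagnesium amide turns the methyl ester into the Weinreb amide and removes the acetyl group in the same operation; the magnesium alkoxide formed first shields the α-carbon from enolisation, so the (S) configuration is retained.

Step 8
Reactants: 13 (S)-2-hydroxy-N-methoxy-N-methyl-2-[4-(tosyloxy)phenyl]acetamide; 14 methyl 3-hydroxy-5-methoxybenzoate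
Product: 15 methyl 3-methoxy-5-{(1R)-2-[methoxy(methyl)amino]-2-oxo-1-[4-(tosyloxy)phenyl]ethoxy}benzoate
Conditions: PPh3, DIAD, toluene, 0 °C to rt
Reagents that add atoms: none
Why: Mitsunobu etherification with inversion, (S) to (R), at a benzylic carbon activated by the amide carbonyl; this sets C2 of unit 1.

Step 9
Reactants: 12 (2R,3R)-5-bromo-3-(3,5-dimethoxyphenyl)-7-methoxy-2-[4-(tosyloxy)phenyl]-2,3-dihydro-1-benzofuran; 15 methyl 3-methoxy-5-{(1R)-2-[methoxy(methyl)amino]-2-oxo-1-[4-(tosyloxy)phenyl]ethoxy}benzoate
Product: 18 methyl 3-methoxy-5-{(1R)-2-oxo-2-(U2)-1-[4-(tosyloxy)phenyl]ethoxy}benzoate, via aryllithium 16 (not isolated), via arylmagnesium bromide 17 (not isolated)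
Conditions: 12, n-BuLi, THF, −78 °C; MgBr2·OEt2, −78 °C; then 15, −78 to −10 °C; aq. NH4Cl
Reagents that add atoms: none
Why: Bromine–lithium exchange should outrun attack on the aryl sulfonate, and transmetalation to magnesium tempers the basicity. Acyl substitution at the Weinreb amide stops at the chelated tetrahedral intermediate, so ketone 18 appears only on quench and the α-centre is not exposed to base; the benzoate is inert at this temperature.

Step 10
Reactants: 18 methyl 3-methoxy-5-{(1R)-2-oxo-2-(U2)-1-[4-(tosyloxy)phenyl]ethoxy}benzoate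
Product: 19 methyl 3-{(1R,2RS)-2-hydroxy-2-(U2)-1-[4-(tosyloxy)phenyl]ethoxy}-5-methoxybenzoate
Conditions: NaBH4, CeCl3·7H2O, MeOH–THF, −40 °C
Reagents that add atoms: none
Why: Luche reduction is fast and nearly neutral, so the acidic α-centre should not epimerise and the ester is untouched; the carbinol configuration does not matter.

Step 11
Reactants: 19 methyl 3-{(1R,2RS)-2-hydroxy-2-(U2)-1-[4-(tosyloxy)phenyl]ethoxy}-5-methoxybenzoate
Product: 20 methyl (2S,3S)-6-methoxy-3-(U2)-2-[4-(tosyloxy)phenyl]-2,3-dihydro-1-benzofuran-4-carboxylate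
Conditions: TfOH (5 mol %), (CF3)2CHOH–CH2Cl2, 0.01 M, −20 to 0 °C
Reagents that add atoms: none
Why: Same Friedel–Crafts cycloalkylation as step 6, with an easier cation because the ring oxygen of unit 2 is para to the cationic carbon. The ring carbon para to methoxy and ortho to the ester attacks; the other ortho carbon lies between two oxygens and para to the ester and is the most deactivated. C3 is set trans to the C2 aryl group as in step 6, and unit 2 is inert because its C2 aryl group is electron-poor.

Step 12
Reactants: 20 methyl (2S,3S)-6-methoxy-3-(U2)-2-[4-(tosyloxy)phenyl]-2,3-dihydro-1-benzofuran-4-carboxylate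
Product: 21 {(2S,3S)-6-methoxy-3-(U2)-2-[4-(tosyloxy)phenyl]-2,3-dihydro-1-benzofuran-4-yl}methanol
Conditions: i-Bu2AlH (excess), CH2Cl2, −78 to 0 °C; aq. potassium sodium tartrate
Reagents that add atoms: none
Why: Hydride reduction of the aryl ester to the benzylic alcohol; aryl sulfonates and aryl ethers tolerate the reagent at this temperature.

Step 13
Reactants: 21 {(2S,3S)-6-methoxy-3-(U2)-2-[4-(tosyloxy)phenyl]-2,3-dihydro-1-benzofuran-4-yl}methanol
Product: 23 (2S,3S)-4-ethynyl-6-methoxy-3-(U2)-2-[4-(tosyloxy)phenyl]-2,3-dihydro-1-benzofuran, via aldehyde 22 (not isolated)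
Conditions: MnO2, THF, rt; then MeOH, K2CO3, dimethyl (1-diazo-2-oxopropyl)phosphonate, 0 °C to rt
Reagents that add atoms: dimethyl (1-diazo-2-oxopropyl)phosphonate, CC(=O)C(=[N+]=[N-])P(=O)(OC)OC
Why: Benzylic oxidation followed in the same flask by the Seyferth–Gilbert homologation in its Ohira–Bestmann form; carbonate in methanol is mild enough for the sulfonates. Aldehyde 22 is not isolated because its ortho C3–H is vinylogously acidic.

Step 14
Reactants: 24 4-iodophenol
Product: 25 4-iodophenyl 4-methylbenzenesulfonate
Conditions: TsCl, Et3N, CH2Cl2, 0 °C to rt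
Reagents that add atoms: 4-methylbenzenesulfonyl chloride, Cc1ccc(cc1)S(Cl)(=O)=O
Why: Routine phenol sulfonylation; the sulfonate later keeps the diaryl alkyne electron-poor.

Step 15
Reactants: 23 (2S,3S)-4-ethynyl-6-methoxy-3-(U2)-2-[4-(tosyloxy)phenyl]-2,3-dihydro-1-benzofuran; 25 4-iodophenyl 4-methylbenzenesulfonate
Product: 26 (2S,3S)-6-methoxy-3-(U2)-2-[4-(tosyloxy)phenyl]-4-{[4-(tosyloxy)phenyl]ethynyl}-2,3-dihydro-1-benzofuran
Conditions: PdCl2(PPh3)2, CuI, Et3N, THF, rt, degassed
Reagents that add atoms: none
Why: Sonogashira coupling of a terminal alkyne with an aryl iodide at room temperature; aryl sulfonates do not undergo oxidative addition with this triphenylphosphine catalyst.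

Step 16
Reactants: 26 (2S,3S)-6-methoxy-3-(U2)-2-[4-(tosyloxy)phenyl]-4-{[4-(tosyloxy)phenyl]ethynyl}-2,3-dihydro-1-benzofuran
Product: 27 (2S,3S)-3-{(2R,3R)-3-(3,5-dihydroxyphenyl)-7-hydroxy-2-[4-(tosyloxy)phenyl]-2,3-dihydro-1-benzofuran-5-yl}-2-[4-(tosyloxy)phenyl]-4-{[4-(tosyloxy)phenyl]ethynyl}-2,3-dihydro-1-benzofuran-6-ol
Conditions: BBr3, CH2Cl2, −78 to 0 °C; MeOH, then H2O
Reagents that add atoms: none
Why: Lewis-acid cleavage of the four aryl methyl ethers; aryl sulfonates survive. The sulfonyloxyphenyl groups keep both O1–C2 bonds from ionising and keep the triple bond too electron-poor for protonation or bromoboration.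

Step 17
Reactants: 27 the tetraphenol tris(toluenesulfonate) of step 16
Product: 28 (2S,3S)-3-[(2R,3R)-3-(3,5-dihydroxyphenyl)-7-hydroxy-2-(4-hydroxyphenyl)-2,3-dihydro-1-benzofuran-5-yl]-2-(4-hydroxyphenyl)-4-[(4-hydroxyphenyl)ethynyl]-2,3-dihydro-1-benzofuran-6-ol
Conditions: KOH, MeOH–THF–H2O, 60 °C, argon; then dilute HCl
Reagents that add atoms: none
Why: Hydroxide attacks sulfur of the three aryl sulfonates and releases the phenoxides; the stereocentres are not involved and air is excluded because the polyphenoxide is oxidisable.

Step 18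
Reactants: 28 the heptaphenol alkyne of step 17
Product: 29 (2S,3S)-3-[(2R,3R)-3-(3,5-dihydroxyphenyl)-7-hydroxy-2-(4-hydroxyphenyl)-2,3-dihydro-1-benzofuran-5-yl]-2-(4-hydroxyphenyl)-4-[(Z)-2-(4-hydroxyphenyl)ethenyl]-2,3-dihydro-1-benzofuran-6-ol
Conditions: H2 (1 atm), Pd on CaCO3 poisoned with Pb(OAc)2, quinoline, EtOAc–MeOH, rt, dark, stopped after one equivalent
Reagents that add atoms: none
Why: Lindlar-type semi-hydrogenation; both hydrogens are delivered from the poisoned palladium surface to the same face of the alkyne, which sets the Z geometry. It is placed last so that the cis-stilbene meets no acid.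

## Compound list

1 | (RS)-4-hydroxymandelic acid | OC(C(=O)O)c1ccc(O)cc1 | starting material
2 | methyl (RS)-2-hydroxy-2-(4-hydroxyphenyl)acetate | COC(=O)C(O)c1ccc(O)cc1 | intermediate
3 | methyl (RS)-2-hydroxy-2-[4-(tosyloxy)phenyl]acetate | COC(=O)C(O)c1ccc(OS(=O)(=O)c2ccc(C)cc2)cc1 | intermediate
4 | methyl (R)-2-hydroxy-2-[4-(tosyloxy)phenyl]acetate | COC(=O)[C@H](O)c1ccc(OS(=O)(=O)c2ccc(C)cc2)cc1 | intermediate
5 | methyl (S)-2-acetoxy-2-[4-(tosyloxy)phenyl]acetate | COC(=O)[C@@H](OC(C)=O)c1ccc(OS(=O)(=O)c2ccc(C)cc2)cc1 | intermediate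
6 | 4-bromo-2-methoxyphenol | COc1cc(Br)ccc1O | starting material
7 | methyl (S)-2-(4-bromo-2-methoxyphenoxy)-2-[4-(tosyloxy)phenyl]acetate | COc1cc(Br)ccc1O[C@@H](c1ccc(OS(=O)(=O)c2ccc(C)cc2)cc1)C(=O)OC | intermediate
8 | 1-bromo-3,5-dimethoxybenzene | COc1cc(Br)cc(OC)c1 | starting material
9 | (S)-2-(4-bromo-2-methoxyphenoxy)-2-[4-(tosyloxy)phenyl]acetaldehyde | COc1cc(Br)ccc1O[C@@H](c1ccc(OS(=O)(=O)c2ccc(C)cc2)cc1)C=O | intermediate
10 | (3,5-dimethoxyphenyl)magnesium bromide | COc1cc([Mg]Br)cc(OC)c1 | intermediate
11 | (1RS,2S)-2-(4-bromo-2-methoxyphenoxy)-1-(3,5-dimethoxyphenyl)-2-[4-(tosyloxy)phenyl]ethan-1-ol | COc1cc(Br)ccc1O[C@@H](c1ccc(OS(=O)(=O)c2ccc(C)cc2)cc1)C(O)c1cc(OC)cc(OC)c1 | intermediate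
12 | (2R,3R)-5-bromo-3-(3,5-dimethoxyphenyl)-7-methoxy-2-[4-(tosyloxy)phenyl]-2,3-dihydro-1-benzofuran | Brc1cc(OC)c2c(c1)[C@@H](c1cc(OC)cc(OC)c1)[C@H](c1ccc(OS(=O)(=O)c3ccc(C)cc3)cc1)O2 | intermediate
13 | (S)-2-hydroxy-N-methoxy-N-methyl-2-[4-(tosyloxy)phenyl]acetamide | CON(C)C(=O)[C@@H](O)c1ccc(OS(=O)(=O)c2ccc(C)cc2)cc1 | intermediate
14 | methyl 3-hydroxy-5-methoxybenzoate | COC(=O)c1cc(O)cc(OC)c1 | starting material
15 | methyl 3-methoxy-5-{(1R)-2-[methoxy(methyl)amino]-2-oxo-1-[4-(tosyloxy)phenyl]ethoxy}benzoate | CON(C)C(=O)[C@H](Oc1cc(OC)cc(c1)C(=O)OC)c1ccc(OS(=O)(=O)c2ccc(C)cc2)cc1 | intermediate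
16 | (U2)lithium, the 5-lithio derivative of 12 | [Li]c1cc(OC)c2c(c1)[C@@H](c1cc(OC)cc(OC)c1)[C@H](c1ccc(OS(=O)(=O)c3ccc(C)cc3)cc1)O2 | intermediate
17 | (U2)magnesium bromide | Br[Mg]c1cc(OC)c2c(c1)[C@@H](c1cc(OC)cc(OC)c1)[C@H](c1ccc(OS(=O)(=O)c3ccc(C)cc3)cc1)O2 | intermediate
18 | methyl 3-methoxy-5-{(1R)-2-oxo-2-(U2)-1-[4-(tosyloxy)phenyl]ethoxy}benzoate | COC(=O)c1cc(OC)cc(c1)O[C@H](c1ccc(OS(=O)(=O)c2ccc(C)cc2)cc1)C(=O)c1cc(OC)c2c(c1)[C@@H](c1cc(OC)cc(OC)c1)[C@H](c1ccc(OS(=O)(=O)c3ccc(C)cc3)cc1)O2 | intermediate
19 | methyl 3-{(1R,2RS)-2-hydroxy-2-(U2)-1-[4-(tosyloxy)phenyl]ethoxy}-5-methoxybenzoate | COC(=O)c1cc(OC)cc(c1)O[C@H](c1ccc(OS(=O)(=O)c2ccc(C)cc2)cc1)C(O)c1cc(OC)c2c(c1)[C@@H](c1cc(OC)cc(OC)c1)[C@H](c1ccc(OS(=O)(=O)c3ccc(C)cc3)cc1)O2 | intermediate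
20 | methyl (2S,3S)-6-methoxy-3-(U2)-2-[4-(tosyloxy)phenyl]-2,3-dihydro-1-benzofuran-4-carboxylate | COC(=O)c1cc(OC)cc2c1[C@H](c1cc(OC)c3c(c1)[C@@H](c1cc(OC)cc(OC)c1)[C@H](c1ccc(OS(=O)(=O)c4ccc(C)cc4)cc1)O3)[C@@H](c1ccc(OS(=O)(=O)c3ccc(C)cc3)cc1)O2 | intermediate
21 | {(2S,3S)-6-methoxy-3-(U2)-2-[4-(tosyloxy)phenyl]-2,3-dihydro-1-benzofuran-4-yl}methanol | OCc1cc(OC)cc2c1[C@H](c1cc(OC)c3c(c1)[C@@H](c1cc(OC)cc(OC)c1)[C@H](c1ccc(OS(=O)(=O)c4ccc(C)cc4)cc1)O3)[C@@H](c1ccc(OS(=O)(=O)c3ccc(C)cc3)cc1)O2 | intermediate
22 | (2S,3S)-6-methoxy-3-(U2)-2-[4-(tosyloxy)phenyl]-2,3-dihydro-1-benzofuran-4-carbaldehyde | O=Cc1cc(OC)cc2c1[C@H](c1cc(OC)c3c(c1)[C@@H](c1cc(OC)cc(OC)c1)[C@H](c1ccc(OS(=O)(=O)c4ccc(C)cc4)cc1)O3)[C@@H](c1ccc(OS(=O)(=O)c3ccc(C)cc3)cc1)O2 | intermediate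
23 | (2S,3S)-4-ethynyl-6-methoxy-3-(U2)-2-[4-(tosyloxy)phenyl]-2,3-dihydro-1-benzofuran | C#Cc1cc(OC)cc2c1[C@H](c1cc(OC)c3c(c1)[C@@H](c1cc(OC)cc(OC)c1)[C@H](c1ccc(OS(=O)(=O)c4ccc(C)cc4)cc1)O3)[C@@H](c1ccc(OS(=O)(=O)c3ccc(C)cc3)cc1)O2 | intermediate
24 | 4-iodophenol | Oc1ccc(I)cc1 | starting material
25 | 4-iodophenyl 4-methylbenzenesulfonate | Cc1ccc(cc1)S(=O)(=O)Oc1ccc(I)cc1 | intermediate
26 | (2S,3S)-6-methoxy-3-(U2)-2-[4-(tosyloxy)phenyl]-4-{[4-(tosyloxy)phenyl]ethynyl}-2,3-dihydro-1-benzofuran | Cc1ccc(cc1)S(=O)(=O)Oc1ccc(cc1)C#Cc1cc(OC)cc2c1[C@H](c1cc(OC)c3c(c1)[C@@H](c1cc(OC)cc(OC)c1)[C@H](c1ccc(OS(=O)(=O)c4ccc(C)cc4)cc1)O3)[C@@H](c1ccc(OS(=O)(=O)c3ccc(C)cc3)cc1)O2 | intermediate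
27 | (2S,3S)-3-{(2R,3R)-3-(3,5-dihydroxyphenyl)-7-hydroxy-2-[4-(tosyloxy)phenyl]-2,3-dihydro-1-benzofuran-5-yl}-2-[4-(tosyloxy)phenyl]-4-{[4-(tosyloxy)phenyl]ethynyl}-2,3-dihydro-1-benzofuran-6-ol | Cc1ccc(cc1)S(=O)(=O)Oc1ccc(cc1)C#Cc1cc(O)cc2c1[C@H](c1cc(O)c3c(c1)[C@@H](c1cc(O)cc(O)c1)[C@H](c1ccc(OS(=O)(=O)c4ccc(C)cc4)cc1)O3)[C@@H](c1ccc(OS(=O)(=O)c3ccc(C)cc3)cc1)O2 | intermediate
28 | (2S,3S)-3-[(2R,3R)-3-(3,5-dihydroxyphenyl)-7-hydroxy-2-(4-hydroxyphenyl)-2,3-dihydro-1-benzofuran-5-yl]-2-(4-hydroxyphenyl)-4-[(4-hydroxyphenyl)ethynyl]-2,3-dihydro-1-benzofuran-6-ol | Oc1ccc(cc1)C#Cc1cc(O)cc2c1[C@H](c1cc(O)c3c(c1)[C@@H](c1cc(O)cc(O)c1)[C@H](c1ccc(O)cc1)O3)[C@@H](c1ccc(O)cc1)O2 | intermediate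
29 | (2S,3S)-3-[(2R,3R)-3-(3,5-dihydroxyphenyl)-7-hydroxy-2-(4-hydroxyphenyl)-2,3-dihydro-1-benzofuran-5-yl]-2-(4-hydroxyphenyl)-4-[(Z)-2-(4-hydroxyphenyl)ethenyl]-2,3-dihydro-1-benzofuran-6-ol | Oc1ccc(/C=C\c2cc(O)cc3c2[C@H](c2cc(O)c4c(c2)[C@@H](c2cc(O)cc(O)c2)[C@H](c2ccc(O)cc2)O4)[C@@H](c2ccc(O)cc2)O3)cc1 | target

## Step count and least certain steps

Total: 18 steps. Longest linear sequence: 15 steps (steps 1 to 6, 9 to 13 and 15 to 18).

Step 6 (key step). The most likely failure is diversion of the poorly stabilised cation before the ring closes. A 1,2-hydride shift or loss of the C2 proton leads to an oxocarbenium ion or enol ether and so to loss of the C2 stereocentre and of the aryloxy group. Migration of the aryloxy group through an oxiranium ion, or capture by the dimethoxyphenyl ring of a second molecule, are the other escapes. The bromine makes these more likely because it lowers the nucleophilicity of the attacking ring carbon. Fallback, from 4 back to 12: the handle is left out of the cyclisation substrate and installed afterwards by a sterically controlled C–H functionalisation. Mitsunobu reaction of 4 with 2-methoxyphenol in place of 6 would give methyl (S)-2-(2-methoxyphenoxy)-2-[4-(tosyloxy)phenyl]acetate F1. Reduction and addition as in step 5 would give (1RS,2S)-1-(3,5-dimethoxyphenyl)-2-(2-methoxyphenoxy)-2-[4-(tosyloxy)phenyl]ethan-1-ol F2, whose more electron-rich ring should cyclise under the conditions of step 6 to (2R,3R)-3-(3,5-dimethoxyphenyl)-7-methoxy-2-[4-(tosyloxy)phenyl]-2,3-dihydro-1-benzofuran F3. C–H borylation with [Ir(OMe)(cod)]2, 4,4'-di-tert-butyl-2,2'-bipyridine and B2pin2 should take place at C5, the only C–H without an ortho substituent, to give the 5-(pinacolboryl) compound F4, and CuBr2 in aqueous methanol would convert this to 12.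

Step 11. The most likely failure is a slow ring closure at the ring carbon flanked by the ester, which would let proton loss from C2 or intermolecular capture of the long-lived cation compete, together with some cis closure. Fallback, from 19 back to 21: the order of reduction and cyclisation is exchanged, so that the ring closes on an arene without the deactivating, crowding ester. Reduction of 19 with i-Bu2AlH would give 3-{(1R,2RS)-2-hydroxy-2-(U2)-1-[4-(tosyloxy)phenyl]ethoxy}-5-methoxybenzyl alcohol F6, and treatment as in step 11 should ionise only the secondary, para-oxygen-stabilised alcohol and give 21 directly. The price is that regiocontrol then rests only on the preference for the position para to methoxy.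

Step 9. The most likely failure is sluggish addition to the hindered amide, so that on warming attack at the benzoate and proton transfer from C–H acidic sites compete; incomplete halogen–lithium exchange is the second concern. Fallback, from 15 back to 19: a far more reactive electrophile is used at low temperature. Reduction of 15 with i-Bu2AlH at −78 °C would give the aldehyde methyl 3-methoxy-5-{(1R)-2-oxo-1-[4-(tosyloxy)phenyl]ethoxy}benzoate F5, used crude at once, and addition of 17 at −78 °C would give 19 directly, bypassing 18 and step 10.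

Step 16. The most likely failure is acid-induced damage while the last, hindered methyl ether is being cleaved: addition of HBr to the triple bond or opening of a benzylic ether as the mixture warms. Fallback, from 26 back to 28: the Lewis acid is replaced by a nucleophile. Sodium ethanethiolate in DMF at about 120 °C removes methyl groups by SN2 attack at carbon and sulfonyl groups by attack at sulfur, and would take 26 to 28 in one operation under non-acidic conditions; no new compound is made (F0).

Step 18. The most likely failure is over-reduction to the bibenzyl and Z to E isomerisation on the metal surface, made worse by adsorption of the polyphenol on the catalyst. Fallback, from 28 back to 29: catalytic hydrogenation is replaced by reduction with activated zinc (zinc dust treated with Cu(OAc)2 and AgNO3) in aqueous methanol. This reduces a conjugated alkyne to the Z alkene by electron transfer and protonation and does not reduce the alkene further; no new compound is made (F0).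

## Further compounds

F1 | step 6 | methyl (S)-2-(2-methoxyphenoxy)-2-[4-(tosyloxy)phenyl]acetate | COc1ccccc1O[C@@H](c1ccc(OS(=O)(=O)c2ccc(C)cc2)cc1)C(=O)OC
F2 | step 6 | (1RS,2S)-1-(3,5-dimethoxyphenyl)-2-(2-methoxyphenoxy)-2-[4-(tosyloxy)phenyl]ethan-1-ol | COc1ccccc1O[C@@H](c1ccc(OS(=O)(=O)c2ccc(C)cc2)cc1)C(O)c1cc(OC)cc(OC)c1
F3 | step 6 | (2R,3R)-3-(3,5-dimethoxyphenyl)-7-methoxy-2-[4-(tosyloxy)phenyl]-2,3-dihydro-1-benzofuran | c1cc(OC)c2c(c1)[C@@H](c1cc(OC)cc(OC)c1)[C@H](c1ccc(OS(=O)(=O)c3ccc(C)cc3)cc1)O2
F4 | step 6 | (2R,3R)-3-(3,5-dimethoxyphenyl)-7-methoxy-5-(4,4,5,5-tetramethyl-1,3,2-dioxaborolan-2-yl)-2-[4-(tosyloxy)phenyl]-2,3-dihydro-1-benzofuran | CC1(C)OB(OC1(C)C)c1cc(OC)c2c(c1)[C@@H](c1cc(OC)cc(OC)c1)[C@H](c1ccc(OS(=O)(=O)c3ccc(C)cc3)cc1)O2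
F5 | step 9 | methyl 3-methoxy-5-{(1R)-2-oxo-1-[4-(tosyloxy)phenyl]ethoxy}benzoate | COC(=O)c1cc(OC)cc(c1)O[C@H](c1ccc(OS(=O)(=O)c2ccc(C)cc2)cc1)C=O
F6 | step 11 | 3-{(1R,2RS)-2-hydroxy-2-(U2)-1-[4-(tosyloxy)phenyl]ethoxy}-5-methoxybenzyl alcohol | OCc1cc(OC)cc(c1)O[C@H](c1ccc(OS(=O)(=O)c2ccc(C)cc2)cc1)C(O)c1cc(OC)c2c(c1)[C@@H](c1cc(OC)cc(OC)c1)[C@H](c1ccc(OS(=O)(=O)c3ccc(C)cc3)cc1)O2
F0 | step 16 | none | none
F0 | step 18 | none | none
A1 | alternative 1 | (2S)-naringenin, (2S)-5,7-dihydroxy-2-(4-hydroxyphenyl)chroman-4-one | O=C1C[C@@H](c2ccc(O)cc2)Oc2cc(O)cc(O)c12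
A2 | alternative 1 | (2S)-7-methoxy-2-(4-methoxyphenyl)-4-oxochroman-5-yl trifluoromethanesulfonate | O=C1C[C@@H](c2ccc(OC)cc2)Oc2cc(OC)cc(OS(=O)(=O)C(F)(F)F)c12
A3 | alternative 1 | methyl (2S,3S)-6-methoxy-2-(4-methoxyphenyl)-4-(triflyloxy)-2,3-dihydro-1-benzofuran-3-carboxylate | FC(F)(F)S(=O)(=O)Oc1cc(OC)cc2c1[C@H](C(=O)OC)[C@@H](c1ccc(OC)cc1)O2
A4 | alternative 2 | methyl 2-{(1S)-1-[(2R,3R)-3-(3,5-dimethoxyphenyl)-7-methoxy-2-(4-methoxyphenyl)-2,3-dihydro-1-benzofuran-5-yl]-2-(4-hydroxyphenyl)ethyl}-3-hydroxy-5-methoxybenzoate | COC(=O)c1cc(OC)cc(O)c1[C@H](c1cc(OC)c2c(c1)[C@@H](c1cc(OC)cc(OC)c1)[C@H](c1ccc(OC)cc1)O2)Cc1ccc(O)cc1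
A5 | alternative 2 | para-quinone methide of A4 (4-oxocyclohexa-2,5-dien-1-ylidene in place of the 4-hydroxybenzyl arm) | COC(=O)c1cc(OC)cc(O)c1[C@H](c1cc(OC)c2c(c1)[C@@H](c1cc(OC)cc(OC)c1)[C@H](c1ccc(OC)cc1)O2)C=C1C=CC(=O)C=C1
A6 | alternative 2 | methyl (2S,3S)-3-[(2R,3R)-3-(3,5-dimethoxyphenyl)-7-methoxy-2-(4-methoxyphenyl)-2,3-dihydro-1-benzofuran-5-yl]-2-(4-hydroxyphenyl)-6-methoxy-2,3-dihydro-1-benzofuran-4-carboxylate | COC(=O)c1cc(OC)cc2c1[C@H](c1cc(OC)c3c(c1)[C@@H](c1cc(OC)cc(OC)c1)[C@H](c1ccc(OC)cc1)O3)[C@@H](c1ccc(O)cc1)O2
A7 | alternative 3 | hydrazone of {2-bromo-4-methoxy-6-[(4-methoxyphenyl)methoxy]phenyl}[(2R,3R)-3-(3,5-dimethoxyphenyl)-7-methoxy-2-(4-methoxyphenyl)-2,3-dihydro-1-benzofuran-5-yl]methanone | NN=C(c1c(Br)cc(OC)cc1OCc1ccc(OC)cc1)c1cc(OC)c2c(c1)[C@@H](c1cc(OC)cc(OC)c1)[C@H](c1ccc(OC)cc1)O2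
A8 | alternative 3 | diaryldiazomethane derived from A7 | [N-]=[N+]=C(c1c(Br)cc(OC)cc1OCc1ccc(OC)cc1)c1cc(OC)c2c(c1)[C@@H](c1cc(OC)cc(OC)c1)[C@H](c1ccc(OC)cc1)O2
A9 | alternative 3 | (2R,3S)-4-bromo-3-[(2R,3R)-3-(3,5-dimethoxyphenyl)-7-methoxy-2-(4-methoxyphenyl)-2,3-dihydro-1-benzofuran-5-yl]-6-methoxy-2-(4-methoxyphenyl)-2,3-dihydro-1-benzofuran (2,3-cis in unit 1) | Brc1cc(OC)cc2c1[C@H](c1cc(OC)c3c(c1)[C@@H](c1cc(OC)cc(OC)c1)[C@H](c1ccc(OC)cc1)O3)[C@H](c1ccc(OC)cc1)O2
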